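The constants 330 /M/s and 16000 /M divide two chemists over this flask, in which J and D give L and G, G binds D as D.G in a fast balance, J passes reversibly into Z, and L crystallises as E.

    J + D → G + L (k1 = 330 /M/s)
    D + G ⇌ D.G, settled at all times (K2 = 16000 /M)
    J ⇌ Z (K3 = 2.3, k3 = 0.017 /s)
    E ⇌ L, rate k4*(cs4 - [L]) while solid is left; crystals form when [L] > cs4 (cs4 = 0.57 mM, k4 = 3.2 /s)

J 0.0010 M; D 2.00 equiv; time 10 s

- part of the J that has reacted at 10 s
- share of the unused D that is free and not bound as D.G, at 10 s

The first calls D the excess reagent. J then decays pseudo-first-order with a half-life of 1.1 s, shorter than 10 s, and 0.136% of J stays at 10 s.

The second counts in fractions of the J charge and uses the binding number, K2 times the J charge, 16.0. Bound G over free G equals this number times free D, which is 32 with D as charged, so nearly all of the G goes bound. Each J reacted then costs two D, free D stays at two per J left, and the rate is second order in J. I reckon with the second. The part of J left is one over one plus two k1 times the J charge times the time, 13.2%, so 86.8% has reacted by step 1. The bound amount equals the binding number times free D times free G, which leaves 34.0% of the unused D free. Z stays uncounted, its forward half-life being 41 s, longer than that of step 1.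

The forecast also sides with the second, “G binds D tightly, so each J reacted uses up nearly two D”. It gives 90.5% (87% to 93%), above my figure, and 35% (31% to 39%).

The flask gives 91.2% and 34.1%.

The first chemist's region is the start of this flask, where D stands as charged and his half-life of 1.1 s applies; at 1.00 s D is down to 61.3% of its charge and J stands at 59.0% against his 51.7%, and at 1.16 s the half-life of J by step 1 is 1.8 s. With 19.3% of the D charge free at 10.0 s, the binding number still puts 6.18 bound G on each free G. The neighbour flask with 0.0025 M of J, at the same equivalents and time, has a binding number of 40.0. The same two steps give 94.3% reacted and 20.2% free, and that flask stands at 19.9%.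

The numbers are invented, and the outcome is calculated.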